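Ring C is cut at C3–C4. The C4 ketone and the enolic C3 hydroxyl of the pyranone are together a dehydrogenated acyloin, so both carbons can enter as aldehydes. In one flask a triazolylidene carbene joins the ring-A formyl carbon (C4) to the aliphatic formyl carbon (C3) by benzoin closure of ring C, and air then dehydrogenates the acyloin to the 3-hydroxychromen-4-one, with no epoxidising reagent near the isopropenyl group. The precursor is a fully protected 2-formylaryl ether of a 2-aryl-2-hydroxyacetaldehyde bearing the (R)-side chain at C8; it is assembled from iodinated phloroglucinaldehyde, an α-bromo arylacetate and a limonene-derived alkylzinc reagent.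

Key step: step 15

Remark on the chemistry: all four phenols are carried as methoxymethyl (MOM) ethers and the tertiary alcohol as a triethylsilyl ether from step 4 onward, so that no bulky, base-labile aryl silyl ether flanks the ring-A aldehyde and a single mild acid treatment ends the synthesis.

Step 1
Reactants: 1 (R)-(+)-limonene
Product: 3 (3R)-6-oxo-3-(prop-1-en-2-yl)heptanal, via limonene ring ozonide 2 (not isolated)
Conditions: O3 (1.0 equiv), CH2Cl2, −78 °C; then PPh3, −78 °C → rt
Reagents that add atoms: ozone, [O-][O+]=O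
Why: Chemoselective ozonolysis: ozone adds to the electron-rich trisubstituted ring alkene far faster than to the 1,1-disubstituted isopropenyl group, so one equivalent at −78 °C and phosphine reduction of the ozonide should open the ring to the keto aldehyde while the stereocentre of limonene, which takes no part, is carried over unchanged.

Step 2
Reactants: 3 (3R)-6-oxo-3-(prop-1-en-2-yl)heptanal
Product: 4 (3R)-6-oxo-3-(prop-1-en-2-yl)heptanoic acid
Conditions: NaClO2, NaH2PO4, 2-methyl-2-butene, t-BuOH/H2O, 0 °C → rt
Reagents that add atoms: sodium chlorite, [Na+].[O-]Cl=O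
Why: Pinnick oxidation: chlorous acid converts only the aldehyde into the carboxylic acid, the ketone is inert, and the hypochlorous acid formed is intercepted by the excess of the more nucleophilic 2-methyl-2-butene before it can attack the isopropenyl group.

Step 3
Reactants: 4 (3R)-6-oxo-3-(prop-1-en-2-yl)heptanoic acid
Product: 5 (3R)-6-hydroxy-6-methyl-3-(prop-1-en-2-yl)heptanoic acid
Conditions: MeMgBr (3.2 equiv), THF, −30 → 0 °C; then 1 M HCl
Reagents that add atoms: methylmagnesium bromide, C[Mg]Br
Why: Grignard addition: the first equivalent of MeMgBr converts the acid into an unreactive magnesium carboxylate and further reagent adds to the methyl ketone to give the dimethyl carbinol, the stereocentre being remote from both carbonyl groups and therefore not epimerisable.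

Step 4
Reactants: 5 (3R)-6-hydroxy-6-methyl-3-(prop-1-en-2-yl)heptanoic acid
Product: 7 (3R)-6-methyl-3-(prop-1-en-2-yl)-6-(triethylsilyloxy)heptanoic acid, via bis-silyl ester 6 (not isolated)
Conditions: Et3SiOTf (2.3 equiv), 2,6-lutidine, CH2Cl2, −40 → 0 °C; then MeOH, K2CO3 (cat.), 0 °C
Reagents that add atoms: triethylsilyl trifluoromethanesulfonate, CC[Si](CC)(CC)OS(=O)(=O)C(F)(F)F
Why: Silylation with a silyl triflate and a hindered pyridine base protects the tertiary alcohol, which would otherwise quench the later organozinc reagent or cyclise onto the primary iodide, and the silyl ester formed at the same time is cleaved selectively by mild methanolysis.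

Step 5
Reactants: 7 (3R)-6-methyl-3-(prop-1-en-2-yl)-6-(triethylsilyloxy)heptanoic acid
Product: 9 (5S)-5-(iodomethyl)-2,6-dimethyl-2-(triethylsilyloxy)hept-6-ene, via Barton ester 8 (not isolated)
Conditions: N-hydroxypyridine-2-thione, DCC, 4-(dimethylamino)pyridine (cat.), CH2Cl2, 0 °C → rt, dark; then CHI3, hν (tungsten lamp), rt
Reagents that add atoms: iodoform, IC(I)I
Why: Barton decarboxylative iodination: photolysis of the thiohydroxamate ester expels CO2 and the primary radical takes iodine from iodoform much faster than a homoallylic radical rearranges, so the carboxyl carbon is excised with retention at the neighbouring stereocentre, whose descriptor changes to S only because CH2I outranks isopropenyl.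

Step 6
Reactants: 10 2,4,6-trihydroxybenzaldehyde
Product: 11 2-hydroxy-4,6-bis(methoxymethoxy)benzaldehyde
Conditions: MOMCl (2.2 equiv), i-Pr2NEt, CH2Cl2, 0 °C → rt
Reagents that add atoms: chloromethyl methyl ether (MOMCl), COCCl
Why: Selective Williamson-type acetalisation: two equivalents of MOMCl etherify the 4-hydroxyl and one ortho-hydroxyl, whereas the remaining ortho-hydroxyl is held in a hydrogen bond to the formyl group and stays free to mark the future O1.

Step 7
Reactants: 11 2-hydroxy-4,6-bis(methoxymethoxy)benzaldehyde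
Product: 12 2-hydroxy-3-iodo-4,6-bis(methoxymethoxy)benzaldehyde
Conditions: BnMe3N·ICl2, NaHCO3, CH2Cl2/MeOH, rt
Reagents that add atoms: benzyltrimethylammonium dichloroiodate, C[N+](C)(C)Cc1ccccc1.Cl[I-]Cl
Why: Electrophilic aromatic iodination: under bicarbonate buffering the dichloroiodate iodinates ortho to the free chelated phenol (C3) in preference to C5, which is flanked by two MOM ethers, the pattern known for 2-hydroxy-4,6-dialkoxyaryl carbonyl compounds, and so places the halogen at the future C8 beside the future O1.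

Step 8
Reactants: 13 2,4-dihydroxyphenylacetic acid
Product: 14 methyl (2,4-dihydroxyphenyl)acetate
Conditions: MeOH, H2SO4 (cat.), reflux
Reagents that add atoms: methanol, CO
Why: Fischer esterification in excess methanol should give the methyl ester, any benzofuranone lactone arising from the ortho-hydroxy acid being opened to the same ester under these conditions.

Step 9
Reactants: 14 methyl (2,4-dihydroxyphenyl)acetate
Product: 15 methyl [2,4-bis(methoxymethoxy)phenyl]acetate
Conditions: MOMCl (2.5 equiv), i-Pr2NEt, CH2Cl2, 0 °C → rt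
Reagents that add atoms: chloromethyl methyl ether (MOMCl), COCCl
Why: Base-mediated MOM etherification of both phenols gives acetal protection that withstands the enolate, carbonate, hydride, Swern and carbene steps that follow.

Step 10
Reactants: 15 methyl [2,4-bis(methoxymethoxy)phenyl]acetate
Product: 17 methyl bromo[2,4-bis(methoxymethoxy)phenyl]acetate (racemic), via silyl ketene acetal 16 (not isolated)
Conditions: LiN(SiMe3)2, THF, −78 °C; Me3SiCl; then NBS, −78 °C
Reagents that add atoms: N-bromosuccinimide, O=C1CCC(=O)N1Br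
Why: Enolate α-bromination by way of the silyl ketene acetal: trapping the lithium enolate with Me3SiCl before NBS is added avoids coupling of enolate with product and bromination of the electron-rich ring, and gives the benzylic α-bromo ester as a racemate whose centre later becomes sp2.

Step 11
Reactants: 12 2-hydroxy-3-iodo-4,6-bis(methoxymethoxy)benzaldehyde; 17 methyl bromo[2,4-bis(methoxymethoxy)phenyl]acetate (racemic)
Product: 18 methyl [2,4-bis(methoxymethoxy)phenyl][2-formyl-6-iodo-3,5-bis(methoxymethoxy)phenoxy]acetate (racemic)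
Conditions: K2CO3, DMF, 0 °C → rt
Reagents that add atoms: none
Why: Williamson ether synthesis: the phenoxide of the only free hydroxyl displaces bromide from the doubly activated benzylic α-bromo ester by SN2 at or below room temperature, conditions under which the Rap–Stoermer-type aldol of the product onto the deactivated formyl group should not occur.

Step 12
Reactants: 9 (5S)-5-(iodomethyl)-2,6-dimethyl-2-(triethylsilyloxy)hept-6-ene; 18 methyl [2,4-bis(methoxymethoxy)phenyl][2-formyl-6-iodo-3,5-bis(methoxymethoxy)phenoxy]acetate (racemic)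
Product: 20 methyl [2,4-bis(methoxymethoxy)phenyl]{2-formyl-3,5-bis(methoxymethoxy)-6-[(2R)-5-methyl-2-(prop-1-en-2-yl)-5-(triethylsilyloxy)hexyl]phenoxy}acetate (epimers at the aryloxy carbon), via alkylzinc iodide 19 (not isolated)
Conditions: 9, Zn dust, LiCl, THF, 40 °C (zinc reagent decanted from excess metal); then 18, Pd(OAc)2 (5 mol%), 2-dicyclohexylphosphino-2',6'-dimethoxybiphenyl (SPhos, 10 mol%), THF/NMP, rt → 50 °C
Reagents that add atoms: none
Why: Negishi cross-coupling: LiCl-assisted zinc insertion gives a primary alkylzinc iodide that tolerates the aldehyde, the ester and its acidic α-hydrogen, and a palladium catalyst bearing the bulky biarylphosphine SPhos should couple it with the di-ortho-oxygenated aryl iodide faster than β-hydride elimination, the stereocentre β to zinc taking no part.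

Step 13
Reactants: 20 methyl [2,4-bis(methoxymethoxy)phenyl]{2-formyl-3,5-bis(methoxymethoxy)-6-[(2R)-5-methyl-2-(prop-1-en-2-yl)-5-(triethylsilyloxy)hexyl]phenoxy}acetate
Product: 21 2-[2,4-bis(methoxymethoxy)phenyl]-2-{2-(hydroxymethyl)-3,5-bis(methoxymethoxy)-6-[(2R)-5-methyl-2-(prop-1-en-2-yl)-5-(triethylsilyloxy)hexyl]phenoxy}ethanol (epimers at the aryloxy carbon)
Conditions: LiAlH4, THF, 0 °C; aqueous work-up
Reagents that add atoms: none
Why: Hydride reduction with LiAlH4 converts the methyl ester and the aryl aldehyde into the two primary alcohols in one operation and leaves the MOM acetals, the silyl ether and the alkene untouched.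

Step 14
Reactants: 21 2-[2,4-bis(methoxymethoxy)phenyl]-2-{2-(hydroxymethyl)-3,5-bis(methoxymethoxy)-6-[(2R)-5-methyl-2-(prop-1-en-2-yl)-5-(triethylsilyloxy)hexyl]phenoxy}ethanol
Product: 22 2-[2,4-bis(methoxymethoxy)phenyl]-2-{2-formyl-3,5-bis(methoxymethoxy)-6-[(2R)-5-methyl-2-(prop-1-en-2-yl)-5-(triethylsilyloxy)hexyl]phenoxy}acetaldehyde (epimers at the aryloxy carbon)
Conditions: (COCl)2, DMSO, CH2Cl2, −78 °C; then Et3N, −78 → −20 °C
Reagents that add atoms: none
Why: Swern oxidation activates both hydroxyls as alkoxysulfonium ions before the base is added, so the dialdehyde should form without lactol or lactone formation and without over-oxidation, and the enolisable α-aryloxy aldehyde is carried on at once without chromatography.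

Step 15
Reactants: 22 2-[2,4-bis(methoxymethoxy)phenyl]-2-{2-formyl-3,5-bis(methoxymethoxy)-6-[(2R)-5-methyl-2-(prop-1-en-2-yl)-5-(triethylsilyloxy)hexyl]phenoxy}acetaldehyde
Product: 25 kushenol G 5,7,2',4'-tetrakis(methoxymethyl) ether triethylsilyl ether, via 4-hydroxychroman-3-one 23 (not isolated), via dihydroflavonol 24 (not isolated)
Conditions: 2-(pentafluorophenyl)-6,7-dihydro-5H-pyrrolo[2,1-c][1,2,4]triazol-2-ium tetrafluoroborate (20 mol%), 1,8-diazabicyclo[5.4.0]undec-7-ene (DBU, 20 mol%), THF, rt, Ar; then DBU (1.5 equiv), air, rt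
Reagents that add atoms: none
Why: Intramolecular benzoin condensation under N-heterocyclic carbene catalysis followed by aerobic dehydrogenation: the triazolylidene adds to one formyl group, proton transfer gives the Breslow intermediate, and this acyl-anion equivalent attacks the other formyl group across the five-atom tether in a 6-exo-trig closure that forms the C3–C4 bond and ring C. Whichever aldehyde is the donor the same bond results, the acyloins 23 and 24 equilibrate through their common enediol, and DBU with air oxidises the enediolate to the 3,4-diketone, whose enol is the aromatic 3-hydroxychromen-4-one 25. The closest known reaction type is the carbene-catalysed intramolecular crossed benzoin cyclisation of 2-formylaryl ethers to 3-hydroxychroman-4-ones, applied here with an aldehyde in place of the ketone acceptor. No lasting stereocentre is created, because C2 and C3 both become sp2 and the side-chain centre is remote from all basic sites. The step needs ring closure to outrun β-elimination of the ring-A aryloxide from the C3 Breslow intermediate as well as aldol reactions of the enolisable α-aryloxy aldehyde, which the six-membered transition state, the small MOM group beside the ring-A aldehyde, an electron-poor N-pentafluorophenyl triazolium salt, low base loading and exclusion of air until closure is complete are chosen to secure. The position of O1 next to the side chain was already fixed in steps 7 and 11, so no regiochemical issue is left to this step.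

Step 16
Reactants: 25 kushenol G 5,7,2',4'-tetrakis(methoxymethyl) ether triethylsilyl ether
Product: 26 kushenol G
Conditions: HCl (1.25 M in MeOH), THF, 0 °C → rt
Reagents that add atoms: none
Why: Acid-catalysed acetal exchange with methanol removes the four phenolic MOM ethers and the tertiary silyl ether in one operation under conditions too mild to protonate the isopropenyl group or ionise the tertiary alcohol, so kushenol G should result with its (R)-centre untouched.

Compound list
1 | (R)-(+)-limonene, (4R)-1-methyl-4-(prop-1-en-2-yl)cyclohex-1-ene | C=C(C)[C@@H]1CCC(C)=CC1 | starting material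
2 | limonene ring ozonide (1,2,4-trioxolane bridging the former C1 and C2, isopropenyl intact, mixture of diastereomers) | C=C(C)[C@@H]1CCC2(C)OOC(C1)O2 | intermediate
3 | (3R)-6-oxo-3-(prop-1-en-2-yl)heptanal | C=C(C)[C@@H](CC=O)CCC(C)=O | intermediate
4 | (3R)-6-oxo-3-(prop-1-en-2-yl)heptanoic acid | C=C(C)[C@@H](CC(=O)O)CCC(C)=O | intermediate
5 | (3R)-6-hydroxy-6-methyl-3-(prop-1-en-2-yl)heptanoic acid | C=C(C)[C@@H](CC(=O)O)CCC(C)(C)O | intermediate
6 | triethylsilyl (3R)-6-methyl-3-(prop-1-en-2-yl)-6-(triethylsilyloxy)heptanoate (bis-silyl ester) | C=C(C)[C@@H](CC(=O)O[Si](CC)(CC)CC)CCC(C)(C)O[Si](CC)(CC)CC | intermediate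
7 | (3R)-6-methyl-3-(prop-1-en-2-yl)-6-(triethylsilyloxy)heptanoic acid | C=C(C)[C@@H](CC(=O)O)CCC(C)(C)O[Si](CC)(CC)CC | intermediate
8 | 2-thioxopyridin-1(2H)-yl (3R)-6-methyl-3-(prop-1-en-2-yl)-6-(triethylsilyloxy)heptanoate (Barton ester) | C=C(C)[C@@H](CC(=O)ON1C=CC=CC1=S)CCC(C)(C)O[Si](CC)(CC)CC | intermediate
9 | (5S)-5-(iodomethyl)-2,6-dimethyl-2-(triethylsilyloxy)hept-6-ene | C=C(C)[C@@H](CI)CCC(C)(C)O[Si](CC)(CC)CC | intermediate
10 | 2,4,6-trihydroxybenzaldehyde | O=Cc1c(O)cc(O)cc1O | starting material
11 | 2-hydroxy-4,6-bis(methoxymethoxy)benzaldehyde | O=Cc1c(O)cc(OCOC)cc1OCOC | intermediate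
12 | 2-hydroxy-3-iodo-4,6-bis(methoxymethoxy)benzaldehyde | O=Cc1c(O)c(I)c(OCOC)cc1OCOC | intermediate
13 | 2,4-dihydroxyphenylacetic acid | O=C(O)Cc1ccc(O)cc1O | starting material
14 | methyl (2,4-dihydroxyphenyl)acetate | COC(=O)Cc1ccc(O)cc1O | intermediate
15 | methyl [2,4-bis(methoxymethoxy)phenyl]acetate | COC(=O)Cc1ccc(OCOC)cc1OCOC | intermediate
16 | O-methyl O-trimethylsilyl ketene acetal of 15 (E/Z mixture) | COC(O[Si](C)(C)C)=Cc1ccc(OCOC)cc1OCOC | intermediate
17 | methyl bromo[2,4-bis(methoxymethoxy)phenyl]acetate (racemic) | COC(=O)C(Br)c1ccc(OCOC)cc1OCOC | intermediate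
18 | methyl [2,4-bis(methoxymethoxy)phenyl][2-formyl-6-iodo-3,5-bis(methoxymethoxy)phenoxy]acetate (racemic) | COC(=O)C(Oc1c(I)c(OCOC)cc(OCOC)c1C=O)c1ccc(OCOC)cc1OCOC | intermediate
19 | [(2S)-5-methyl-2-(prop-1-en-2-yl)-5-(triethylsilyloxy)hexyl]zinc iodide | C=C(C)[C@@H](C[Zn]I)CCC(C)(C)O[Si](CC)(CC)CC | intermediate
20 | methyl [2,4-bis(methoxymethoxy)phenyl]{2-formyl-3,5-bis(methoxymethoxy)-6-[(2R)-5-methyl-2-(prop-1-en-2-yl)-5-(triethylsilyloxy)hexyl]phenoxy}acetate (epimers at the aryloxy carbon) | C=C(C)[C@H](CCC(C)(C)O[Si](CC)(CC)CC)Cc1c(OCOC)cc(OCOC)c(C=O)c1OC(C(=O)OC)c1ccc(OCOC)cc1OCOC | intermediate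
21 | 2-[2,4-bis(methoxymethoxy)phenyl]-2-{2-(hydroxymethyl)-3,5-bis(methoxymethoxy)-6-[(2R)-5-methyl-2-(prop-1-en-2-yl)-5-(triethylsilyloxy)hexyl]phenoxy}ethanol (epimers at the aryloxy carbon) | C=C(C)[C@H](CCC(C)(C)O[Si](CC)(CC)CC)Cc1c(OCOC)cc(OCOC)c(CO)c1OC(CO)c1ccc(OCOC)cc1OCOC | intermediate
22 | 2-[2,4-bis(methoxymethoxy)phenyl]-2-{2-formyl-3,5-bis(methoxymethoxy)-6-[(2R)-5-methyl-2-(prop-1-en-2-yl)-5-(triethylsilyloxy)hexyl]phenoxy}acetaldehyde (epimers at the aryloxy carbon) | C=C(C)[C@H](CCC(C)(C)O[Si](CC)(CC)CC)Cc1c(OCOC)cc(OCOC)c(C=O)c1OC(C=O)c1ccc(OCOC)cc1OCOC | intermediate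
23 | 2-[2,4-bis(methoxymethoxy)phenyl]-4-hydroxy-5,7-bis(methoxymethoxy)-8-[(2R)-5-methyl-2-(prop-1-en-2-yl)-5-(triethylsilyloxy)hexyl]chroman-3-one (diastereomer mixture) | C=C(C)[C@H](CCC(C)(C)O[Si](CC)(CC)CC)Cc1c(OCOC)cc(OCOC)c2c1OC(c1ccc(OCOC)cc1OCOC)C(=O)C2O | intermediate
24 | 2-[2,4-bis(methoxymethoxy)phenyl]-3-hydroxy-5,7-bis(methoxymethoxy)-8-[(2R)-5-methyl-2-(prop-1-en-2-yl)-5-(triethylsilyloxy)hexyl]chroman-4-one (protected dihydroflavonol, diastereomer mixture) | C=C(C)[C@H](CCC(C)(C)O[Si](CC)(CC)CC)Cc1c(OCOC)cc(OCOC)c2c1OC(c1ccc(OCOC)cc1OCOC)C(O)C2=O | intermediate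
25 | kushenol G 5,7,2',4'-tetrakis(methoxymethyl) ether triethylsilyl ether: 2-[2,4-bis(methoxymethoxy)phenyl]-3-hydroxy-5,7-bis(methoxymethoxy)-8-[(2R)-5-methyl-2-(prop-1-en-2-yl)-5-(triethylsilyloxy)hexyl]chromen-4-one | C=C(C)[C@H](CCC(C)(C)O[Si](CC)(CC)CC)Cc1c(OCOC)cc(OCOC)c2c(=O)c(O)c(-c3ccc(OCOC)cc3OCOC)oc12 | intermediate
26 | kushenol G, 2-(2,4-dihydroxyphenyl)-3,5,7-trihydroxy-8-[(2R)-5-hydroxy-5-methyl-2-(prop-1-en-2-yl)hexyl]chromen-4-one | C=C(C)[C@H](CCC(C)(C)O)Cc1c(O)cc(O)c2c(=O)c(O)c(-c3ccc(O)cc3O)oc12 | target

Total step count: 16.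
Longest linear sequence: 10 steps (steps 1–5 and 12–16, from (R)-limonene).

Steps most likely to fail

1. Step 15. The Breslow intermediate at C3 may expel the ring-A aryloxide by β-elimination (redox isomerisation instead of C–C bond formation), the enolisable aldehyde may enter aldol pathways, or the aerobic dehydrogenation may stall or run on to oxidative cleavage of the flavonolate. Fallback: setting out from dialdehyde 22, the same C3–C4 bond would be made reductively. SmI2 (THF, t-BuOH, −78 °C) should effect an intramolecular pinacol coupling of the two formyl groups to the protected flavan-3,4-diol F1 (diastereomer mixture). A double Swern oxidation [(CF3CO)2O, DMSO, CH2Cl2, −78 °C; Et3N] should then take both carbinols to the 3,4-diketone, whose stable enol is 25, where the route is rejoined.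

2. Step 12. Oxidative addition and transmetalation at the doubly ortho-substituted iodide may be slow, so that protodeiodination or β-hydride elimination and chain isomerisation take over; zinc insertion into the β-branched iodide may also be sluggish. Fallback: setting out from iodophenol 12, the cross-coupling would be moved ahead of the etherification, so that the iodide carries only small neighbours and no acidic C–H. Acetylation (Ac2O, pyridine) gives 2-formyl-6-iodo-3,5-bis(methoxymethoxy)phenyl acetate F2. Negishi coupling of F2 with 19 under the same catalyst gives the side-chain-bearing aryl acetate F3. K2CO3 in MeOH releases the 3-alkyl-2-hydroxy-4,6-bis(methoxymethoxy)benzaldehyde F4, and Williamson etherification of F4 with bromide 17 (K2CO3, DMF) returns to 20.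

3. Step 5. The radical chain may break down, the homoallylic radical may rearrange by 1,2-vinyl shift, or iodoform-derived radicals may add to the isopropenyl group. Fallback: setting out from acid 7, the carboxyl carbon would be exchanged for boron and then oxygen, and the iodide made by a polar substitution. Esterification with N-hydroxyphthalimide (N,N'-diisopropylcarbodiimide, 4-(dimethylamino)pyridine cat.) gives the redox-active ester F5. Light-driven decarboxylative borylation with bis(catecholato)diboron in N,N-dimethylacetamide, followed by pinacol/Et3N, gives the pinacol boronate F6. NaBO3·4H2O oxidises F6 to the primary alcohol F7, and an Appel reaction (I2, PPh3, imidazole) converts F7 into iodide 9.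

Further compounds
F1 | step 15 | 2-[2,4-bis(methoxymethoxy)phenyl]-5,7-bis(methoxymethoxy)-8-[(2R)-5-methyl-2-(prop-1-en-2-yl)-5-(triethylsilyloxy)hexyl]chromane-3,4-diol | C=C(C)[C@H](CCC(C)(C)O[Si](CC)(CC)CC)Cc1c(OCOC)cc(OCOC)c2c1OC(c1ccc(OCOC)cc1OCOC)C(O)C2O
F2 | step 12 | 2-formyl-6-iodo-3,5-bis(methoxymethoxy)phenyl acetate | CC(=O)Oc1c(I)c(OCOC)cc(OCOC)c1C=O
F3 | step 12 | 2-formyl-3,5-bis(methoxymethoxy)-6-[(2R)-5-methyl-2-(prop-1-en-2-yl)-5-(triethylsilyloxy)hexyl]phenyl acetate | C=C(C)[C@H](CCC(C)(C)O[Si](CC)(CC)CC)Cc1c(OCOC)cc(OCOC)c(C=O)c1OC(C)=O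
F4 | step 12 | 2-hydroxy-4,6-bis(methoxymethoxy)-3-[(2R)-5-methyl-2-(prop-1-en-2-yl)-5-(triethylsilyloxy)hexyl]benzaldehyde | C=C(C)[C@H](CCC(C)(C)O[Si](CC)(CC)CC)Cc1c(OCOC)cc(OCOC)c(C=O)c1O
F5 | step 5 | 1,3-dioxoisoindolin-2-yl (3R)-6-methyl-3-(prop-1-en-2-yl)-6-(triethylsilyloxy)heptanoate | C=C(C)[C@@H](CC(=O)ON1C(=O)c2ccccc2C1=O)CCC(C)(C)O[Si](CC)(CC)CC
F6 | step 5 | 4,4,5,5-tetramethyl-2-[(2S)-5-methyl-2-(prop-1-en-2-yl)-5-(triethylsilyloxy)hexyl]-1,3,2-dioxaborolane | C=C(C)[C@@H](CB1OC(C)(C)C(C)(C)O1)CCC(C)(C)O[Si](CC)(CC)CC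
F7 | step 5 | (2S)-5-methyl-2-(prop-1-en-2-yl)-5-(triethylsilyloxy)hexan-1-ol | C=C(C)[C@@H](CO)CCC(C)(C)O[Si](CC)(CC)CC
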